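The substrate in this flask leaves by a first-order step to side product A, a second-order step to side product B, and coupling to the target.

substrate 0.30 M; solid reagent 0.540 M; time 15 d

    substrate → side product A (k1 = 5.6 × 10⁻⁵ s⁻¹)
    2 substrate → side product B (k2 = 8.5 × 10⁻⁵ L mol⁻¹ s⁻¹)
    substrate + coupling partner → target (k3 = 1.6 × 10⁻⁴ L mol⁻¹ s⁻¹)
    solid reagent ⇌ coupling partner, rate k4*(cs4 - [coupling partner]) while solid is left; crystals form when [coupling partner] > cs4 (cs4 = 0.24 M, k4 = 2.5 × 10⁻⁵ s⁻¹)
    coupling partner → decomposed reagent (k5 = 5.7 × 10⁻⁶ s⁻¹)

- in percentages every species weighs as the substrate in it: one side product B counts as two
- two of one species on the left: rate k times its square, two consumed each time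
- as a solid, counted per litre of solution: solid reagent
- at the start none of the solid reagent is in solution
- the reaction counts as stopped when no species that holds the substrate changes by six tenths of a point or more over the second half of the time
- run time (flask): 15 d

- at 15 d, what has stopped the reaction, if anything has (for what has run out or reacted, a solid counts together with what of it has only dissolved) (it is still moving / all of the substrate has reacted)
- amount of target at 15 d, in percent of the substrate charged

Turn the first question round. For this flask to be still moving at 15 d, substrate would have to be still reacting over the second half of that time. But its half-life by the first-order step alone is 0.14 d, so 15 d holds 105 such half-lives, and I expect the substrate to be consumed. You therefore ask where it goes, not when it stops.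

The first-order loss grows with the substrate concentration and the second-order loss with its square, so the two are equal at one concentration. Call it the crossover concentration c*, the first-order constant over twice the second-order constant: 0.329 M. With C for the charge, and with coupling set aside as an approximation, integrating the two losses gives side product A a share of c*/C times the natural logarithm of one plus C/c*, which for this flask is 71.1% of the substrate not coupled. My reckoning stops there, short of a target figure.

The forecast says that all of the substrate has reacted, and it puts the target at 10%: “a rough integration of the coupling rate gives only about a tenth of the substrate as target”.

In the flask, all of the substrate has reacted, with 8.76% of target, and substrate stands at 0% at 3.00 d. Of the substrate not coupled in this flask, side product A holds 70.0% at 15.0 d, beside the 71.1% reckoned. The neighbour charged with 1.2 M of substrate starts 3.65 times c*, above it, and the same rule gives side product A 42.1% of the uncoupled substrate there. That neighbour ends with 39.4% of side product A against 56.6% of side product B, a share of 41.0%.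

The numbers are those of an exercise, and the outcome is calculated.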